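## The problem

Ebenfuran VI (15) is a 2-aryl-1-benzofuran-3-carbaldehyde without any stereocentre, so the difficulty lies entirely in regiochemistry and chemoselectivity. Ring A (the benzo ring) is substituted at five of its six carbons: the fusion carbons C3a and C7a, a free hydroxyl at C4, the 3-hydroxy-3-methylbutyl chain at C5 and a methoxy group at C6; only C7 carries hydrogen. Placing a carbon chain between two oxygens of a phloroglucinol-type ring and then telling those oxygens apart (O4 free, O6 methylated) is what benzofuran syntheses from preformed arenes do badly. Ring B at C2 asks the same question again (O2′ methylated, O4′ free), and C3 must end as an aldehyde flanked by the aryl group and the C4 hydroxyl. The tertiary alcohol sits three carbons from ring A and ortho to the C4 phenol: acid would close it to a 2,2-dimethylchroman or dehydrate it, and the electron-rich furan aldehyde tolerates neither strong acid nor strong oxidants, so the late steps must be neutral or basic. The enabling feature is that C4(OH)–C5(alkyl)–C6(O)–C7(H) is a 2-alkylresorcinol, that is, an enolized 1,3-diketone. C4 can come from an ester carbonyl on a furan, C7 from a methyl group next to it, and C6 and C5 from the carbonyl and α-carbon of 6,6-dimethyl-δ-valerolactone, whose remaining carbons and ring oxygen are exactly the hydroxylated side chain.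

## Retrosynthesis

The last disconnection is the O4′–benzyl bond: 15 is traced to its benzyl ether 14. The ring B phenol must be masked through amide base, methylation and hydride steps. Of the groups that survive these, benzyl is the one removed under neutral conditions, which the tertiary alcohol demands; an acid-labile group would invite chroman formation. The forward hydrogenolysis must spare the formyl group, which is deactivated as a vinylogous formate and by chelation to O4–H.

The C3 carbon is then adjusted in oxidation level: aldehyde 14 from primary alcohol 13, and 13 from methyl ester 12. An ester is preferred over an aldehyde or acetal as the group carried through the annulation because it is inert to the amide base, comes free of charge from the furan synthesis and serves as hydrogen-bond acceptor in the methylation. The price is two steps. The forward steps need an ester reduction beside a free phenol and an oxidation that touches only the activated primary alcohol.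

The O6–CH3 bond is cut next, leading from 12 to the 4,6-diol 11. Methylation after ring formation is dictated by the key step, which delivers both oxygens as phenoxides. Differentiation rests on the hydrogen bond from O4–H to the C3 ester carbonyl and on the greater hindrance at O4, the same basis as the selective 7-O-methylation of 5,7-dihydroxyflavones.

The key disconnection cuts C6–C7 and C4–C5 of ring A, taking 11 back to furan diester 6 and lactone 9 through the open keto diester 10. A Michael–Dieckmann variant with an unsaturated lactone would place carbon, not oxygen, at C6, so 1,2-acylation followed by Claisen closure is the version that fits the resorcinol pattern. Cuts through the furan or the biaryl bond would leave the pentasubstituted ring A to be made separately. This cut builds it from two simple pieces, installs the complete side chain with its tertiary alcohol and leaves the C3 ester as the aldehyde precursor. The forward reaction asks for C-acylation of a lateral anion by a lactone and for ring closure through the less acidic α′-position of the resulting ketone.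

Lactone 9 is cut at the C–CH3 bond and the lactone C–O bond, giving 5-oxohexanoic acid 7 by way of hydroxy acid 8. A methyl nucleophile adds to the ketone of the carboxylate salt and the tertiary hydroxy acid lactonizes on acidification.

Furan 6 is opened at its two C–O bonds to the 1,4-diketone 5 (Paal–Knorr), and 5 is cut at the central C–C bond into β-keto ester 3 and methyl 2-chloro-3-oxobutanoate 4. The alternative aldol-first (Feist–Benary) mode of union would give a different substitution pattern. The alkylation route fixes the 2-aryl-5-methyl-3,4-diester pattern by connectivity alone, since only the two ketones can form the furan.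

β-Keto ester 3 is cut at the bond between the ketone α-carbon and the ester carbon, leading to acetophenone 2, and 2 to the commercial phenol 1 by O-benzylation. Ring B thus enters with both of its oxygens already differentiated.

## Roads not taken

Alternative 1: The furan is cut at C2–C3. An aryldiazoacetate A2, in which ring A carries the ring B benzyl ether on the ortho oxygen, would be decomposed by Rh2(OAc)4. The carbenoid inserts into the ether OCH2 bond to give the cis-2,3-dihydrobenzofuran A1. Dehydrogenation to the furan, ester-to-aldehyde adjustment and desilylation would follow.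
- Merits: insertion into a C–H bond that is both benzylic and α to oxygen, with five-membered ring formation, is among the most dependable carbenoid reactions. Ring B is attached late by a simple etherification, and all phenols arrive already differentiated, so no selective methylation is needed. In these respects it is at least as secure as the chosen plan.
- Weak points: the key step does not address the real problem. The pentasubstituted ring A arylacetate must be made beforehand by stepwise arene chemistry. Two stereocentres are created only to be erased by an extra oxidation. Three silyl ethers are carried. The diazo carbon is flanked by two ortho substituents. The C3 ester needs the same redox adjustment as in the chosen plan.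
- Comparison: the chosen plan sets against the stronger precedent a shorter sequence in which the key step itself creates the crowded ring A.

Alternative 2: The biaryl bond C2–C1′ is cut, with the C3 carbon tied to ring B as a lactone. Pd(OAc)2 with Ag2CO3 would couple the C2–H of benzofuran ester A4 with the ortho C–H of its 3-benzyloxyphenyl group, giving coumestan A3. Lactone reduction, methylation of the liberated O2′–H, oxidation and hydrogenolysis would follow.
- Merits: the tether delivers the C3 carbon and the ring B oxygen together. The phenol freed on opening is exactly the one to be methylated, so ring B differentiation is automatic. No halide or organometallic partner is required. This is more elegant than carrying a benzyl-protected acetophenone.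
- Weak points: A4 already contains the complete ring A pattern, so the hard part is again left to the starting material. The aryl ester offers two ortho C–H sites. Twofold C–H coupling needs a stoichiometric silver oxidant and heat, in the presence of a tertiary alcohol and two benzyl ethers. Four steps remain after the coupling.
- Comparison: the chosen plan is shorter overall and solves ring A, at the cost of one selective methylation.

Alternative 3: The cut removes C3–CHO, C3–C3a and O1–C2 at once. HBF4·OEt2 would join salicylaldehyde A6 with diazoketone A7. Loss of N2 with 1,2-shift of ring A gives a 2-aryl-1,3-dicarbonyl intermediate, which cyclodehydrates to the 3-formylbenzofuran A5.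
- Merits: this is the most convergent plan. It delivers C3 directly at the aldehyde level, which is better than the reduction and reoxidation of the chosen plan.
- Weak points: the intermediate holds an aldehyde and an aryl ketone, and the phenol may close on the more electrophilic formyl group, which would give the 3-aroyl isomer. The established versions of this reaction use diazo esters, where no such competition exists. Strong protic acid meets a tertiary oxygenated chain and electron-rich benzyl ethers. The tertiary acetate must later be removed beside an aldehyde. A6 needs its own multistep synthesis with regioselective formylation and benzylation of a 2-alkylphloroglucinol.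
- Comparison: the chosen plan accepts two extra redox steps in exchange for unambiguous regiochemistry and a ring A that is built, not bought.

Key step: step 6

## Route

Assumption: 1, 4 and 7 are taken as commercial. Compound 5 is formed and used as a mixture of diastereomers and enol tautomers, since both of its stereocentres vanish in step 4.

Step 1
Reactants: 1 1-(4-hydroxy-2-methoxyphenyl)ethanone
Product: 2 1-[4-(benzyloxy)-2-methoxyphenyl]ethanone
Conditions: BnBr, K2CO3, acetone, reflux
Reagents that add atoms: benzyl bromide, BrCc1ccccc1
Why: Williamson etherification of the only acidic hydroxyl; the benzyl ether withstands every later base and hydride step and leaves at the end under neutral conditions.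

Step 2
Reactants: 2 1-[4-(benzyloxy)-2-methoxyphenyl]ethanone
Product: 3 methyl 3-[4-(benzyloxy)-2-methoxyphenyl]-3-oxopropanoate
Conditions: NaH (2.5 equiv), (MeO)2CO, THF, reflux; then AcOH
Reagents that add atoms: dimethyl carbonate, COC(=O)OC
Why: Crossed Claisen condensation (C-methoxycarbonylation) of a methyl ketone; irreversible deprotonation of the β-keto ester product drives it to completion.

Step 3
Reactants: 3 methyl 3-[4-(benzyloxy)-2-methoxyphenyl]-3-oxopropanoate; 4 methyl 2-chloro-3-oxobutanoate
Product: 5 dimethyl 2-acetyl-3-[4-(benzyloxy)-2-methoxybenzoyl]butanedioate (mixture of diastereomers)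
Conditions: NaH (1.05 equiv), THF, 0 °C; then 4, 0 → 25 °C
Reagents that add atoms: none
Why: SN2 C-alkylation of a β-keto ester sodium enolate by an α-chloro-β-keto ester, the classical entry to 2,3-diacylsuccinates; the preformed enolate in an aprotic solvent favours direct displacement over aldol-first (Feist–Benary) addition.

Step 4
Reactants: 5 dimethyl 2-acetyl-3-[4-(benzyloxy)-2-methoxybenzoyl]butanedioate
Product: 6 dimethyl 2-[4-(benzyloxy)-2-methoxyphenyl]-5-methylfuran-3,4-dicarboxylate
Conditions: p-TsOH·H2O (cat.), toluene, reflux, Dean–Stark
Reagents that add atoms: none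
Why: Paal–Knorr furan synthesis; only the two ketone carbonyls of the 1,4-diketone can cyclize and dehydrate, so the 2-aryl-5-methyl-3,4-diester pattern follows from connectivity.

Step 5
Reactants: 7 5-oxohexanoic acid
Product: 9 6,6-dimethyltetrahydro-2H-pyran-2-one, via 5-hydroxy-5-methylhexanoic acid 8 (not isolated)
Conditions: MeMgCl (2.5 equiv), THF, 0 → 25 °C; aq. HCl; then p-TsOH·H2O (cat.), CH2Cl2, 25 °C
Reagents that add atoms: methylmagnesium chloride, C[Mg]Cl
Why: The first equivalent of Grignard reagent forms the carboxylate and the second adds to the ketone (Grignard addition); the tertiary δ-hydroxy acid then lactonizes under acid catalysis.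

Step 6
Reactants: 6 dimethyl 2-[4-(benzyloxy)-2-methoxyphenyl]-5-methylfuran-3,4-dicarboxylate; 9 6,6-dimethyltetrahydro-2H-pyran-2-one
Product: 11 methyl 2-[4-(benzyloxy)-2-methoxyphenyl]-4,6-dihydroxy-5-(3-hydroxy-3-methylbutyl)-1-benzofuran-3-carboxylate, via keto diester 10 (not isolated)
Conditions: LiN(i-Pr)2 (1.1 equiv), THF, −78 °C; 9 (1.2 equiv), −78 °C; then LiN(i-Pr)2 (2.5 equiv), −78 → 25 °C; AcOH quench
Reagents that add atoms: none
Why: LiN(i-Pr)2 removes a proton from the 5-methyl group of 6, which is acidified as the vinylogous α-position of the C4 ester, and the dienolate adds through carbon to the carbonyl of 9; the lithium lactolate is expected to persist at −78 °C and so should not quench unreacted anion. On warming with the second charge of base the lactolate opens to keto alkoxide 10, which is deprotonated first at the furylic CH2 and then at the former lactone α-carbon. This α′-carbanion attacks the adjacent C4 ester in a 6-(enolendo)-exo-trig Claisen (Dieckmann-type) closure, methoxide is lost and the cyclic 1,3-diketone is drained irreversibly as the aromatic bisphenoxide, the thermodynamic sink of the sequence. The closest known reaction type is the acylation of laterally lithiated ortho-toluates and their heteroaromatic analogues by esters, lactones or Weinreb amides, followed by base-induced ring closure to 1,3-dihydroxyarenes. No stereocentre is formed. Regiochemistry is fixed by the substrate: only the C4 ester lies within six-membered reach of the carbanion, whereas the C3 ester would require a seven-membered closure and survives. C-acylation is secured over O-acylation (pyranone formation through the furylic enolate oxygen) by forming the dianion with excess strong base, and the tertiary alkoxide released from the lactone is a spectator that becomes the side-chain alcohol. The AcOH quench keeps the medium too weakly acidic for chroman formation.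

Step 7
Reactants: 11 methyl 2-[4-(benzyloxy)-2-methoxyphenyl]-4,6-dihydroxy-5-(3-hydroxy-3-methylbutyl)-1-benzofuran-3-carboxylate
Product: 12 methyl 2-[4-(benzyloxy)-2-methoxyphenyl]-4-hydroxy-5-(3-hydroxy-3-methylbutyl)-6-methoxy-1-benzofuran-3-carboxylate
Conditions: MeI (1.05 equiv), K2CO3, acetone, 25 °C
Reagents that add atoms: iodomethane, CI
Why: Williamson methylation with one equivalent of electrophile; O4–H is hydrogen bonded to the C3 ester carbonyl and flanked by the chain and the ester, whereas O6–H is free and less hindered, as in the selective 7-O-methylation of 5,7-dihydroxyflavones; the tertiary alcohol is not alkylated by carbonate base.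

Step 8
Reactants: 12 methyl 2-[4-(benzyloxy)-2-methoxyphenyl]-4-hydroxy-5-(3-hydroxy-3-methylbutyl)-6-methoxy-1-benzofuran-3-carboxylate
Product: 13 2-[4-(benzyloxy)-2-methoxyphenyl]-3-(hydroxymethyl)-5-(3-hydroxy-3-methylbutyl)-6-methoxy-1-benzofuran-4-ol
Conditions: LiAlH4 (3 equiv), THF, 0 °C; aq. potassium sodium tartrate (KNaC4H4O6) work-up
Reagents that add atoms: none
Why: Hydride reduction of an ester to the primary alcohol; the phenol and the tertiary alcohol are held as aluminates and set free again by the neutral tartrate work-up, which avoids acid-induced chroman formation or ionization of the furan-3-ylmethanol.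

Step 9
Reactants: 13 2-[4-(benzyloxy)-2-methoxyphenyl]-3-(hydroxymethyl)-5-(3-hydroxy-3-methylbutyl)-6-methoxy-1-benzofuran-4-ol
Product: 14 2-[4-(benzyloxy)-2-methoxyphenyl]-4-hydroxy-5-(3-hydroxy-3-methylbutyl)-6-methoxy-1-benzofuran-3-carbaldehyde
Conditions: activated MnO2 (excess), CH2Cl2, 25 °C
Reagents that add atoms: none
Why: MnO2 oxidizes only the activated (hetero-benzylic) primary alcohol under neutral heterogeneous conditions; the tertiary alcohol cannot be oxidized, and the aldehyde formed is stabilized by the hydrogen bond to O4–H.

Step 10
Reactants: 14 2-[4-(benzyloxy)-2-methoxyphenyl]-4-hydroxy-5-(3-hydroxy-3-methylbutyl)-6-methoxy-1-benzofuran-3-carbaldehyde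
Product: 15 Ebenfuran VI, 4-hydroxy-2-(4-hydroxy-2-methoxyphenyl)-5-(3-hydroxy-3-methylbutyl)-6-methoxy-1-benzofuran-3-carbaldehyde
Conditions: H2 (1 atm), 10% Pd/C, EtOAc, 25 °C, stopped after one equivalent of H2
Reagents that add atoms: none
Why: Hydrogenolysis of a benzyl aryl ether; the formyl group is a chelated vinylogous formate and reduces slowly, the tetrasubstituted furan double bond is inert at 1 atm, and the neutral medium spares the tertiary alcohol.

## Compound list

1 | 1-(4-hydroxy-2-methoxyphenyl)ethanone | CC(=O)c1ccc(O)cc1OC | starting material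
2 | 1-[4-(benzyloxy)-2-methoxyphenyl]ethanone | CC(=O)c1ccc(OCc2ccccc2)cc1OC | intermediate
3 | methyl 3-[4-(benzyloxy)-2-methoxyphenyl]-3-oxopropanoate | COC(=O)CC(=O)c1ccc(OCc2ccccc2)cc1OC | intermediate
4 | methyl 2-chloro-3-oxobutanoate | COC(=O)C(Cl)C(C)=O | starting material
5 | dimethyl 2-acetyl-3-[4-(benzyloxy)-2-methoxybenzoyl]butanedioate (mixture of diastereomers) | COC(=O)C(C(C)=O)C(C(=O)OC)C(=O)c1ccc(OCc2ccccc2)cc1OC | intermediate
6 | dimethyl 2-[4-(benzyloxy)-2-methoxyphenyl]-5-methylfuran-3,4-dicarboxylate | COC(=O)c1c(C)oc(-c2ccc(OCc3ccccc3)cc2OC)c1C(=O)OC | intermediate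
7 | 5-oxohexanoic acid | CC(=O)CCCC(=O)O | starting material
8 | 5-hydroxy-5-methylhexanoic acid | CC(C)(O)CCCC(=O)O | intermediate (not isolated)
9 | 6,6-dimethyltetrahydro-2H-pyran-2-one | CC1(C)CCCC(=O)O1 | intermediate
10 | dimethyl 2-[4-(benzyloxy)-2-methoxyphenyl]-5-(6-hydroxy-6-methyl-2-oxoheptyl)furan-3,4-dicarboxylate | COC(=O)c1c(CC(=O)CCCC(C)(C)O)oc(-c2ccc(OCc3ccccc3)cc2OC)c1C(=O)OC | intermediate (not isolated)
11 | methyl 2-[4-(benzyloxy)-2-methoxyphenyl]-4,6-dihydroxy-5-(3-hydroxy-3-methylbutyl)-1-benzofuran-3-carboxylate | COC(=O)c1c(-c2ccc(OCc3ccccc3)cc2OC)oc2cc(O)c(CCC(C)(C)O)c(O)c12 | intermediate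
12 | methyl 2-[4-(benzyloxy)-2-methoxyphenyl]-4-hydroxy-5-(3-hydroxy-3-methylbutyl)-6-methoxy-1-benzofuran-3-carboxylate | COC(=O)c1c(-c2ccc(OCc3ccccc3)cc2OC)oc2cc(OC)c(CCC(C)(C)O)c(O)c12 | intermediate
13 | 2-[4-(benzyloxy)-2-methoxyphenyl]-3-(hydroxymethyl)-5-(3-hydroxy-3-methylbutyl)-6-methoxy-1-benzofuran-4-ol | OCc1c(-c2ccc(OCc3ccccc3)cc2OC)oc2cc(OC)c(CCC(C)(C)O)c(O)c12 | intermediate
14 | 2-[4-(benzyloxy)-2-methoxyphenyl]-4-hydroxy-5-(3-hydroxy-3-methylbutyl)-6-methoxy-1-benzofuran-3-carbaldehyde | O=Cc1c(-c2ccc(OCc3ccccc3)cc2OC)oc2cc(OC)c(CCC(C)(C)O)c(O)c12 | intermediate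
15 | Ebenfuran VI, 4-hydroxy-2-(4-hydroxy-2-methoxyphenyl)-5-(3-hydroxy-3-methylbutyl)-6-methoxy-1-benzofuran-3-carbaldehyde | COc1cc(O)ccc1-c1oc2cc(OC)c(CCC(C)(C)O)c(O)c2c1C=O | target

## Step count and least certain steps

Total: 10 steps. Longest linear sequence: 9 steps (steps 1–4 and 6–10); step 5 is a one-step side branch.

Step 6 (key step). The lateral anion may act as a base toward the α-protons of 9 instead of adding to its carbonyl. Ring closure may also stall at the furylic enolate, or divert to O-acylation, because the required α′-position is the less acidic one.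
- Fallback: separate the two bond formations and change the electrophile, setting out from 6 and 9 and returning at 11.
- 9 is opened with MeNH(OMe)·HCl and AlMe3 to 5-hydroxy-N-methoxy-N,5-dimethylhexanamide F1.
- F1 is silylated (Et3SiOTf, 2,6-lutidine) to N-methoxy-N,5-dimethyl-5-[(triethylsilyl)oxy]hexanamide F2.
- The lateral anion of 6 is acylated by this Weinreb amide, a reliable partner for toluate-type anions, giving the isolable ketone dimethyl 2-[4-(benzyloxy)-2-methoxyphenyl]-5-{6-methyl-2-oxo-6-[(triethylsilyl)oxy]heptyl}furan-3,4-dicarboxylate F3.
- KOt-Bu in THF then effects the Claisen closure under equilibrating conditions to methyl 2-[4-(benzyloxy)-2-methoxyphenyl]-4,6-dihydroxy-5-{3-methyl-3-[(triethylsilyl)oxy]butyl}-1-benzofuran-3-carboxylate F4.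
- Bu4NF removes the silyl group to give 11.

Step 3. Compound 4 is more acidic than 3, so proton exchange can stall the alkylation, and chlorine transfer between the two enolates would lead to homo-coupling.
- Fallback: an aldol-first union that avoids the enolate/α-halo-β-keto ester pair, setting out from 3 and returning at 6.
- 3 is treated with commercial methyl 3-bromo-2-oxobutanoate and Et3N in THF (interrupted Feist–Benary reaction). The enolate adds to the highly electrophilic keto ester carbonyl and the enol oxygen displaces bromide.
- This gives dimethyl 2-[4-(benzyloxy)-2-methoxyphenyl]-4-hydroxy-5-methyl-4,5-dihydrofuran-3,4-dicarboxylate F5.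
- Dehydration with catalytic p-TsOH in toluene gives 6.

Step 7. Discrimination between O4 and O6 may be insufficient, because the hydrogen bond to the ester closes a seven-membered ring and may be weak; O4-methylation or double methylation would result.
- Fallback: postpone the methylation to the aldehyde stage, where the chelate to the unhindered formyl oxygen is stronger. It sets out from 11 and returns at 14.
- LiAlH4 reduces 11 to 2-[4-(benzyloxy)-2-methoxyphenyl]-3-(hydroxymethyl)-5-(3-hydroxy-3-methylbutyl)-1-benzofuran-4,6-diol F6.
- MnO2 oxidizes F6 to 2-[4-(benzyloxy)-2-methoxyphenyl]-4,6-dihydroxy-5-(3-hydroxy-3-methylbutyl)-1-benzofuran-3-carbaldehyde F7.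
- Me3SiCHN2 in MeOH/toluene, a reagent that spares chelated phenols, methylates O6 to give 14.

Step 8. The aluminium alkoxide of the electron-rich furan-3-ylmethanol may ionize, assisted by O1 and the 2-aryl group, and be reduced further. The alcohol may also decompose on work-up.
- Fallback: avoid the alcohol oxidation level, setting out from 12 and returning at 14, so that step 9 is bypassed as well.
- Aminolysis of 12 with MeNH(OMe)·HCl and excess i-PrMgCl gives 2-[4-(benzyloxy)-2-methoxyphenyl]-4-hydroxy-5-(3-hydroxy-3-methylbutyl)-N,6-dimethoxy-N-methyl-1-benzofuran-3-carboxamide F8.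
- Reduction with i-Bu2AlH at −78 °C stops at the chelated tetrahedral intermediate and gives 14 on work-up.

Step 10. Hydrogenation may continue at the formyl group after the benzyl ether is cleaved.
- Fallback: move the hydrogenolysis to the ester stage, where nothing else is reducible, setting out from 12 and returning at 15.
- H2 and 10% Pd/C convert 12 into methyl 4-hydroxy-2-(4-hydroxy-2-methoxyphenyl)-5-(3-hydroxy-3-methylbutyl)-6-methoxy-1-benzofuran-3-carboxylate F9.
- LiAlH4 at 0 °C, kept cold to limit quinone-methide-type over-reduction, gives 3-(hydroxymethyl)-2-(4-hydroxy-2-methoxyphenyl)-5-(3-hydroxy-3-methylbutyl)-6-methoxy-1-benzofuran-4-ol F10.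
- MnO2 oxidizes F10 to 15.

## Further compounds

F1 | step 6 | 5-hydroxy-N-methoxy-N,5-dimethylhexanamide | CON(C)C(=O)CCCC(C)(C)O
F2 | step 6 | N-methoxy-N,5-dimethyl-5-[(triethylsilyl)oxy]hexanamide | CON(C)C(=O)CCCC(C)(C)O[Si](CC)(CC)CC
F3 | step 6 | dimethyl 2-[4-(benzyloxy)-2-methoxyphenyl]-5-{6-methyl-2-oxo-6-[(triethylsilyl)oxy]heptyl}furan-3,4-dicarboxylate | COC(=O)c1c(CC(=O)CCCC(C)(C)O[Si](CC)(CC)CC)oc(-c2ccc(OCc3ccccc3)cc2OC)c1C(=O)OC
F4 | step 6 | methyl 2-[4-(benzyloxy)-2-methoxyphenyl]-4,6-dihydroxy-5-{3-methyl-3-[(triethylsilyl)oxy]butyl}-1-benzofuran-3-carboxylate | COC(=O)c1c(-c2ccc(OCc3ccccc3)cc2OC)oc2cc(O)c(CCC(C)(C)O[Si](CC)(CC)CC)c(O)c12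
F5 | step 3 | dimethyl 2-[4-(benzyloxy)-2-methoxyphenyl]-4-hydroxy-5-methyl-4,5-dihydrofuran-3,4-dicarboxylate (mixture of diastereomers) | COC(=O)C1=C(c2ccc(OCc3ccccc3)cc2OC)OC(C)C1(O)C(=O)OC
F6 | step 7 | 2-[4-(benzyloxy)-2-methoxyphenyl]-3-(hydroxymethyl)-5-(3-hydroxy-3-methylbutyl)-1-benzofuran-4,6-diol | OCc1c(-c2ccc(OCc3ccccc3)cc2OC)oc2cc(O)c(CCC(C)(C)O)c(O)c12
F7 | step 7 | 2-[4-(benzyloxy)-2-methoxyphenyl]-4,6-dihydroxy-5-(3-hydroxy-3-methylbutyl)-1-benzofuran-3-carbaldehyde | O=Cc1c(-c2ccc(OCc3ccccc3)cc2OC)oc2cc(O)c(CCC(C)(C)O)c(O)c12
F8 | step 8 | 2-[4-(benzyloxy)-2-methoxyphenyl]-4-hydroxy-5-(3-hydroxy-3-methylbutyl)-N,6-dimethoxy-N-methyl-1-benzofuran-3-carboxamide | CON(C)C(=O)c1c(-c2ccc(OCc3ccccc3)cc2OC)oc2cc(OC)c(CCC(C)(C)O)c(O)c12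
F9 | step 10 | methyl 4-hydroxy-2-(4-hydroxy-2-methoxyphenyl)-5-(3-hydroxy-3-methylbutyl)-6-methoxy-1-benzofuran-3-carboxylate | COC(=O)c1c(-c2ccc(O)cc2OC)oc2cc(OC)c(CCC(C)(C)O)c(O)c12
F10 | step 10 | 3-(hydroxymethyl)-2-(4-hydroxy-2-methoxyphenyl)-5-(3-hydroxy-3-methylbutyl)-6-methoxy-1-benzofuran-4-ol | OCc1c(-c2ccc(O)cc2OC)oc2cc(OC)c(CCC(C)(C)O)c(O)c12
A1 | alternative 1 | methyl cis-4-(tert-butyldimethylsilyloxy)-2-[4-(tert-butyldimethylsilyloxy)-2-methoxyphenyl]-6-methoxy-5-[3-methyl-3-(triethylsilyloxy)butyl]-2,3-dihydro-1-benzofuran-3-carboxylate (racemic, one enantiomer drawn) | COC(=O)[C@@H]1[C@H](c2ccc(O[Si](C)(C)C(C)(C)C)cc2OC)Oc2cc(OC)c(CCC(C)(C)O[Si](CC)(CC)CC)c(O[Si](C)(C)C(C)(C)C)c21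
A2 | alternative 1 | methyl 2-{2-(tert-butyldimethylsilyloxy)-6-{[4-(tert-butyldimethylsilyloxy)-2-methoxyphenyl]methoxy}-4-methoxy-3-[3-methyl-3-(triethylsilyloxy)butyl]phenyl}-2-diazoacetate | COC(=O)C(=[N+]=[N-])c1c(OCc2ccc(O[Si](C)(C)C(C)(C)C)cc2OC)cc(OC)c(CCC(C)(C)O[Si](CC)(CC)CC)c1O[Si](C)(C)C(C)(C)C
A3 | alternative 2 | 3,7-bis(benzyloxy)-8-(3-hydroxy-3-methylbutyl)-9-methoxy-6H-benzofuro[3,2-c]chromen-6-one | O=C1Oc2cc(OCc3ccccc3)ccc2-c2oc3cc(OC)c(CCC(C)(C)O)c(OCc4ccccc4)c3c21
A4 | alternative 2 | 3-(benzyloxy)phenyl 4-(benzyloxy)-5-(3-hydroxy-3-methylbutyl)-6-methoxy-1-benzofuran-3-carboxylate | O=C(Oc1cccc(OCc2ccccc2)c1)c1coc2cc(OC)c(CCC(C)(C)O)c(OCc3ccccc3)c12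
A5 | alternative 3 | 4-{4-(benzyloxy)-2-[4-(benzyloxy)-2-methoxyphenyl]-3-formyl-6-methoxy-1-benzofuran-5-yl}-2-methylbutan-2-yl acetate | O=Cc1c(-c2ccc(OCc3ccccc3)cc2OC)oc2cc(OC)c(CCC(C)(C)OC(C)=O)c(OCc3ccccc3)c12
A6 | alternative 3 | 4-[2-(benzyloxy)-3-formyl-4-hydroxy-6-methoxyphenyl]-2-methylbutan-2-yl acetate | O=Cc1c(O)cc(OC)c(CCC(C)(C)OC(C)=O)c1OCc1ccccc1
A7 | alternative 3 | 1-[4-(benzyloxy)-2-methoxyphenyl]-2-diazoethan-1-one | [N-]=[N+]=CC(=O)c1ccc(OCc2ccccc2)cc1OC
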